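**Retrosynthetic overview**

1. Target 25 comes from the macrocyclic 2-aryloxycyclohexanone 22 by dehydrogenation of ring C, debenzylation and oxidation of ring D. The feature used: in ring C the hydroxyl carbon (para to the ethylene chain to ring B) and the carbon bearing the ring A oxygen (meta to that chain) correspond to the C1 carbonyl and a C2 alpha carbon of a 4-alkylcyclohexanone, whose two alpha carbons are equivalent by the mirror plane through C1 and C4.
2. 22 comes from the seco alpha-bromoketone phenol 21 by forming the bond from the ring A oxygen to C2 of ring C, which closes the 18-membered ring.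
3. 21 comes from 17 by ketal removal and alpha-bromination; 17 comes from aldehyde 12 and a free-phenol ring A ylide by Wittig reaction and diimide reduction.
4. 12 comes from an Ullmann diaryl ether coupling of the ring D bromoaldehyde 11 (from methoxyhydroquinone by benzylation, bromination para to OMe, ortho-lithiation/formylation) with the ring B phenol 6 (from a 3-hydroxybenzyl ylide and ketal aldehyde 3, then hydrogenation).
5. Ring order: rings A, B and D are bought as benzenes and ring C is carried as a cyclohexanone; the macrocycle is closed in step 13, ring C becomes a benzene in step 14, and the ring D quinone is revealed in steps 15 and 16.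

Key step: step 13

Remark: compounds 19 to 22 carry sp3 stereocentres on the future ring C and are used as racemic diastereomer mixtures, because step 14 removes all of them and the target is achiral.

**Route**

Step 1
Reactants: 1 3-hydroxybenzyl alcohol
Product: 2 (3-hydroxybenzyl)triphenylphosphonium bromide
Conditions: PPh3·HBr (1.05 equiv), MeCN, reflux
Reagents that add atoms: triphenylphosphine hydrobromide, [Br-].c1ccc(cc1)[PH+](c1ccccc1)c1ccccc1
Why: Under HBr the benzylic alcohol ionises and is trapped by triphenylphosphine (phosphonium salt formation from a benzylic alcohol), so the salt should form without protecting the phenol.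

Step 2
Reactants: 2 (3-hydroxybenzyl)triphenylphosphonium bromide; 3 1,4-dioxaspiro[4.5]decane-8-carbaldehyde
Product: 5 3-[2-(1,4-dioxaspiro[4.5]decan-8-yl)ethenyl]phenol (E/Z mixture), via phenoxide ylide 4 (not isolated)
Conditions: 2 (1.2 equiv), KOC(CH3)3 (2.3 equiv), THF, 0 °C; then 3, 0 °C to rt; pH 7 buffer
Reagents that add atoms: potassium tert-butoxide, CC(C)(C)[O-].[K+] (its potassium appears only in 4)
Why: Wittig olefination: two equivalents of base give the semi-stabilised phenoxide ylide, which should olefinate the aliphatic aldehyde while the ketal is inert to base, and the alkene geometry is irrelevant because the double bond is saturated next.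

Step 3
Reactants: 5 3-[2-(1,4-dioxaspiro[4.5]decan-8-yl)ethenyl]phenol
Product: 6 3-[2-(1,4-dioxaspiro[4.5]decan-8-yl)ethyl]phenol
Conditions: H2 (1 atm), 10% Pd/C, EtOAc, rt
Reagents that add atoms: none
Why: Catalytic hydrogenation of a styrene-type alkene should leave the ketal and the phenol untouched, and no stereocentre arises because C8 of the spiroketal carries two identical ring arms.

Step 4
Reactants: 7 2-methoxybenzene-1,4-diol
Product: 8 1,4-bis(benzyloxy)-2-methoxybenzene
Conditions: BnBr (2.3 equiv), K2CO3, DMF, N2, rt to 50 °C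
Reagents that add atoms: benzyl bromide, BrCc1ccccc1
Why: Williamson ether synthesis on both hydroquinone oxygens, run under nitrogen to keep the electron-rich hydroquinone from air oxidation.

Step 5
Reactants: 8 1,4-bis(benzyloxy)-2-methoxybenzene
Product: 9 1,4-bis(benzyloxy)-2-bromo-5-methoxybenzene
Conditions: NBS (1.05 equiv), MeCN, 0 °C
Reagents that add atoms: N-bromosuccinimide, O=C1CCC(=O)N1Br
Why: Electrophilic aromatic bromination should go to the one position that is para to the methoxy group, ortho to a benzyloxy group and not flanked on both sides, as in the bromination of 1,2,4-trimethoxybenzene.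

Step 6
Reactants: 9 1,4-bis(benzyloxy)-2-bromo-5-methoxybenzene
Product: 11 3,6-bis(benzyloxy)-2-bromo-5-methoxybenzaldehyde, via aryllithium 10 (not isolated)
Conditions: LiN(iPr)2 (1.15 equiv), THF, −78 °C; then DMF, −78 °C to 0 °C; 1 M HCl
Reagents that add atoms: lithium diisopropylamide, CC(C)[N-]C(C)C.[Li+] (its lithium appears only in 10); N,N-dimethylformamide, CN(C)C=O
Why: Directed ortho-lithiation then formylation: the C–H flanked by bromine and a benzyloxy group is the most acidic one, and the amide base at −78 °C should deprotonate it without bromine–lithium exchange or aryne formation before DMF traps the aryllithium.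

Step 7
Reactants: 11 3,6-bis(benzyloxy)-2-bromo-5-methoxybenzaldehyde; 6 3-[2-(1,4-dioxaspiro[4.5]decan-8-yl)ethyl]phenol
Product: 12 3,6-bis(benzyloxy)-2-{3-[2-(1,4-dioxaspiro[4.5]decan-8-yl)ethyl]phenoxy}-5-methoxybenzaldehyde
Conditions: CuI (20 mol%), picolinic acid (40 mol%), K3PO4 (2 equiv), DMSO, 90 °C
Reagents that add atoms: none
Why: Ullmann-type copper-catalysed diaryl ether synthesis, in which the ortho-formyl group assists coupling at the C–Br bond and the unhindered meta-alkylphenol is a good nucleophile, while benzyl ethers, ketal and the non-enolisable aldehyde should tolerate the mild base.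

Step 8
Reactants: 13 4-hydroxybenzyl alcohol
Product: 14 (4-hydroxybenzyl)triphenylphosphonium bromide
Conditions: PPh3·HBr (1.05 equiv), MeCN, reflux
Reagents that add atoms: triphenylphosphine hydrobromide, [Br-].c1ccc(cc1)[PH+](c1ccccc1)c1ccccc1
Why: Same phosphonium salt formation as in step 1, the para-hydroxybenzyl cation being trapped by the phosphine faster than it can oligomerise.

Step 9
Reactants: 14 (4-hydroxybenzyl)triphenylphosphonium bromide; 12 3,6-bis(benzyloxy)-2-{3-[2-(1,4-dioxaspiro[4.5]decan-8-yl)ethyl]phenoxy}-5-methoxybenzaldehyde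
Product: 16 4-[2-(3,6-bis(benzyloxy)-2-{3-[2-(1,4-dioxaspiro[4.5]decan-8-yl)ethyl]phenoxy}-5-methoxyphenyl)ethenyl]phenol (E/Z mixture), via phenoxide ylide 15 (not isolated)
Conditions: 14 (1.5 equiv), KOC(CH3)3 (3.0 equiv), THF, 0 °C; then 12, rt; pH 7 buffer
Reagents that add atoms: potassium tert-butoxide, CC(C)(C)[O-].[K+] (its potassium appears only in 15)
Why: Wittig olefination of a non-enolisable 2,6-dioxygenated benzaldehyde with an electron-rich phenoxide ylide, which brings in ring A with its phenol already free; the alkene geometry is irrelevant.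

Step 10
Reactants: 16 the stilbene from step 9
Product: 17 4-[2-(3,6-bis(benzyloxy)-2-{3-[2-(1,4-dioxaspiro[4.5]decan-8-yl)ethyl]phenoxy}-5-methoxyphenyl)ethyl]phenol
Conditions: TsNHNH2 (10 equiv, in portions), NaOAc (12 equiv), THF/H2O, reflux
Reagents that add atoms: none
Why: Diimide reduction transfers H2 to the stilbene double bond in a concerted way and cannot hydrogenolyse the benzyl ethers, and the ketone is still masked as the ketal so that no tosylhydrazone can form.

Step 11
Reactants: 17 the bibenzyl ketal phenol from step 10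
Product: 18 4-[2-(3-{3,6-bis(benzyloxy)-2-[2-(4-hydroxyphenyl)ethyl]-4-methoxyphenoxy}phenyl)ethyl]cyclohexan-1-one
Conditions: 2 M HCl, THF, rt
Reagents that add atoms: water, O
Why: Acid-catalysed ketal hydrolysis, under which benzyl and diaryl ethers are stable, should release the symmetric 4-substituted cyclohexanone.

Step 12
Reactants: 18 4-[2-(3-{3,6-bis(benzyloxy)-2-[2-(4-hydroxyphenyl)ethyl]-4-methoxyphenoxy}phenyl)ethyl]cyclohexan-1-one
Product: 21 2-bromo-4-[2-(3-{3,6-bis(benzyloxy)-2-[2-(4-hydroxyphenyl)ethyl]-4-methoxyphenoxy}phenyl)ethyl]cyclohexan-1-one (racemic cis/trans mixture), via bis-silyl enol ether 19 (not isolated), via silylated bromoketone 20 (not isolated)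
Conditions: Me3SiOSO2CF3 (2.4 equiv), Et3N (4 equiv), CH2Cl2, 0 °C; then NBS (1.0 equiv), THF, −78 °C; then 1 M HCl/THF, 0 °C
Reagents that add atoms: trimethylsilyl trifluoromethanesulfonate, C[Si](C)(C)OS(=O)(=O)C(F)(F)F (its silicon appears only in 19 and 20); N-bromosuccinimide, O=C1CCC(=O)N1Br
Why: Alpha-bromination through the silyl enol ether: soft enolisation also masks the phenol as its silyl ether, the enol ether should react with one equivalent of NBS at −78 °C far faster than any arene, the symmetric ketone gives a single constitution, the new C–Br stereocentre is uncontrolled and irrelevant, and mild acid frees the phenol again.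

Step 13
Reactants: 21 2-bromo-4-[2-(3-{3,6-bis(benzyloxy)-2-[2-(4-hydroxyphenyl)ethyl]-4-methoxyphenoxy}phenyl)ethyl]cyclohexan-1-one
Product: 22 macrocyclic 2-aryloxycyclohexanone (18-membered ring; racemic diastereomer mixture)
Conditions: Cs2CO3 (3 equiv), MeCN, 50 °C, syringe-pump addition of 21 to about 1 mM
Reagents that add atoms: none
Why: Carbonate generates the ring A phenoxide, which displaces bromide at the carbon alpha to the ketone in an SN2 reaction whose transition state is stabilised by the adjacent C=O pi system. The closest known reaction is the Williamson O-alkylation of phenols with 2-bromocyclohexanone under carbonate base, which gives 2-aryloxycyclohexanones. The 18-membered ring closes by exo attack of the tethered phenoxide on a flexible sp3 carbon (18-exo-tet macro-etherification), and slow addition at high dilution should favour ring closure over oligomerisation. The new C–O stereocentre forms with inversion and is not controlled relative to C4 (it also epimerises under the base), which is harmless because both sp3 centres disappear in step 14. The step needs O- over C-alkylation and substitution over dehydrobromination or Favorskii contraction, and the weakly basic phenoxide/carbonate pair in a polar aprotic solvent should secure both. Regiochemistry needs no control, because the mirror plane through C1 and C4 of the cyclohexanone makes both alpha carbons equivalent, so the ring A oxygen necessarily ends up meta to the chain.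

Step 14
Reactants: 22 macrocyclic 2-aryloxycyclohexanone
Product: 23 macrocyclic bis(bibenzyl) with ring C as a 2-aryloxyphenol and ring D as the dibenzyl ether
Conditions: Pd(OCOCF3)2 (10 mol%), 2-(dimethylamino)pyridine (20 mol%), TsOH·H2O (40 mol%), O2 (1 atm), DMSO, 80 °C
Reagents that add atoms: none
Why: Palladium-catalysed aerobic dehydrogenation of a cyclohexanone to a phenol: two rounds of palladium enolate formation and beta-hydride elimination give a dienone that tautomerises to the phenol, O2 reoxidises zerovalent palladium, and benzyl and diaryl ethers are not touched because no hydrogen gas is present.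

Step 15
Reactants: 23 macrocyclic dibenzyl ether
Product: 24 macrocyclic hydroquinone (ring D as 2-methoxy-1,4-hydroquinone)
Conditions: H2 (1 atm), 10% Pd/C, EtOAc/MeOH, rt; filtration under argon
Reagents that add atoms: none
Why: Hydrogenolysis of the two aryl benzyl ethers should be clean because the molecule otherwise holds only diaryl ethers, a methyl ether and a phenol.

Step 16
Reactants: 24 macrocyclic hydroquinone
Product: 25 target quinone CNP0332646.0
Conditions: Ag2O (1.2 equiv), Na2SO4, Et2O/THF, rt
Reagents that add atoms: none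
Why: Oxidation of a hydroquinone to the para-quinone with silver oxide is fast for this electron-rich trioxygenated ring, and the ring C monophenol should survive a near-stoichiometric amount of oxidant.

**Compound list**

1 | 3-hydroxybenzyl alcohol | OCc1cccc(O)c1 | starting material
2 | (3-hydroxybenzyl)triphenylphosphonium bromide | [Br-].Oc1cccc(C[P+](c2ccccc2)(c2ccccc2)c2ccccc2)c1 | intermediate
3 | 1,4-dioxaspiro[4.5]decane-8-carbaldehyde | O=CC1CCC2(CC1)OCCO2 | starting material
4 | potassium 3-[(triphenylphosphoranylidene)methyl]phenolate (phenoxide ylide) | [K+].[O-]c1cccc(C=P(c2ccccc2)(c2ccccc2)c2ccccc2)c1 | intermediate (not isolated)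
5 | 3-[2-(1,4-dioxaspiro[4.5]decan-8-yl)ethenyl]phenol, E/Z mixture | Oc1cccc(C=CC2CCC3(CC2)OCCO3)c1 | intermediate
6 | 3-[2-(1,4-dioxaspiro[4.5]decan-8-yl)ethyl]phenol | Oc1cccc(CCC2CCC3(CC2)OCCO3)c1 | intermediate
7 | 2-methoxybenzene-1,4-diol (methoxyhydroquinone) | COc1cc(O)ccc1O | starting material
8 | 1,4-bis(benzyloxy)-2-methoxybenzene | COc1cc(OCc2ccccc2)ccc1OCc1ccccc1 | intermediate
9 | 1,4-bis(benzyloxy)-2-bromo-5-methoxybenzene | COc1cc(OCc2ccccc2)c(Br)cc1OCc1ccccc1 | intermediate
10 | [3,6-bis(benzyloxy)-2-bromo-5-methoxyphenyl]lithium | COc1cc(OCc2ccccc2)c(Br)c([Li])c1OCc1ccccc1 | intermediate (not isolated)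
11 | 3,6-bis(benzyloxy)-2-bromo-5-methoxybenzaldehyde | COc1cc(OCc2ccccc2)c(Br)c(C=O)c1OCc1ccccc1 | intermediate
12 | 3,6-bis(benzyloxy)-2-{3-[2-(1,4-dioxaspiro[4.5]decan-8-yl)ethyl]phenoxy}-5-methoxybenzaldehyde | COc1cc(OCc2ccccc2)c(Oc2cccc(CCC3CCC4(CC3)OCCO4)c2)c(C=O)c1OCc1ccccc1 | intermediate
13 | 4-hydroxybenzyl alcohol | OCc1ccc(O)cc1 | starting material
14 | (4-hydroxybenzyl)triphenylphosphonium bromide | [Br-].Oc1ccc(C[P+](c2ccccc2)(c2ccccc2)c2ccccc2)cc1 | intermediate
15 | potassium 4-[(triphenylphosphoranylidene)methyl]phenolate (phenoxide ylide) | [K+].[O-]c1ccc(C=P(c2ccccc2)(c2ccccc2)c2ccccc2)cc1 | intermediate (not isolated)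
16 | 4-[2-(3,6-bis(benzyloxy)-2-{3-[2-(1,4-dioxaspiro[4.5]decan-8-yl)ethyl]phenoxy}-5-methoxyphenyl)ethenyl]phenol, E/Z mixture | COc1cc(OCc2ccccc2)c(Oc2cccc(CCC3CCC4(CC3)OCCO4)c2)c(C=Cc2ccc(O)cc2)c1OCc1ccccc1 | intermediate
17 | 4-[2-(3,6-bis(benzyloxy)-2-{3-[2-(1,4-dioxaspiro[4.5]decan-8-yl)ethyl]phenoxy}-5-methoxyphenyl)ethyl]phenol | COc1cc(OCc2ccccc2)c(Oc2cccc(CCC3CCC4(CC3)OCCO4)c2)c(CCc2ccc(O)cc2)c1OCc1ccccc1 | intermediate
18 | 4-[2-(3-{3,6-bis(benzyloxy)-2-[2-(4-hydroxyphenyl)ethyl]-4-methoxyphenoxy}phenyl)ethyl]cyclohexan-1-one | COc1cc(OCc2ccccc2)c(Oc2cccc(CCC3CCC(=O)CC3)c2)c(CCc2ccc(O)cc2)c1OCc1ccccc1 | intermediate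
19 | bis(trimethylsilyl) derivative of 18: trimethylsilyl enol ether of the ketone and trimethylsilyl ether of the ring A phenol, racemic | COc1cc(OCc2ccccc2)c(Oc2cccc(CCC3CCC(O[Si](C)(C)C)=CC3)c2)c(CCc2ccc(O[Si](C)(C)C)cc2)c1OCc1ccccc1 | intermediate (not isolated)
20 | 2-bromo ketone 21 with the ring A phenol still as its trimethylsilyl ether, racemic diastereomer mixture | COc1cc(OCc2ccccc2)c(Oc2cccc(CCC3CCC(=O)C(Br)C3)c2)c(CCc2ccc(O[Si](C)(C)C)cc2)c1OCc1ccccc1 | intermediate (not isolated)
21 | 2-bromo-4-[2-(3-{3,6-bis(benzyloxy)-2-[2-(4-hydroxyphenyl)ethyl]-4-methoxyphenoxy}phenyl)ethyl]cyclohexan-1-one, racemic cis/trans mixture (seco bromoketone phenol) | COc1cc(OCc2ccccc2)c(Oc2cccc(CCC3CCC(=O)C(Br)C3)c2)c(CCc2ccc(O)cc2)c1OCc1ccccc1 | intermediate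
22 | macrocyclic 2-aryloxycyclohexanone: the ring A oxygen bonded to C2 of the 4-substituted cyclohexanone in place of bromine, 18-membered ring, ring D as 1,4-bis(benzyloxy)-2-methoxyarene, racemic diastereomer mixture | COc1cc(OCc5ccccc5)c2Oc3cccc(c3)CCC3CCC(=O)C(C3)Oc3ccc(cc3)CCc2c1OCc1ccccc1 | intermediate
23 | macrocyclic bis(bibenzyl): ring C as 2-aryloxyphenol with OH para to the ethylene bridge, ring D as dibenzyl ether | COc1cc(OCc5ccccc5)c2Oc3cccc(c3)CCc3ccc(O)c(c3)Oc3ccc(cc3)CCc2c1OCc1ccccc1 | intermediate
24 | macrocyclic hydroquinone: 23 without the two benzyl groups | COc1cc(O)c2Oc3cccc(c3)CCc3ccc(O)c(c3)Oc3ccc(cc3)CCc2c1O | intermediate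
25 | CNP0332646.0, macrocyclic methoxy-aryloxy-para-quinone (achiral) | COC1=CC(=O)C2=C(CCc3ccc(cc3)Oc3cc(ccc3O)CCc3cccc(c3)O2)C1=O | target

**Step count and risks**

Total step count: 16. Longest linear sequence: 12 steps (steps 4 to 7 and 9 to 16 from 7; equally steps 1 to 3, 7 and 9 to 16 from 1).

Steps most likely to fail:

Step 13 (macro-etherification). Loss of HBr to the enone, base-induced ring contraction, or intermolecular etherification may outrun ring closure at the secondary alpha carbon. The fallback keeps the same O–C bond but uses an electrophile that cannot eliminate. It sets out from 18 through its bis-silyl enol ether 19: Saegusa–Ito oxidation (Pd(OAc)2, MeCN, rt, aqueous work-up) should give the 4-substituted cyclohex-2-enone F1, and nucleophilic epoxidation (H2O2, NaOH, MeOH, 0 °C) the 2,3-epoxy ketone F2. Slow addition of F2 to Cs2CO3 in DMF at 80 °C at high dilution should let the ring A phenoxide open the epoxide at the alpha carbon, and loss of water then gives the macrocyclic 2-aryloxycyclohex-2-enone F3. This is the known alpha-attack of oxygen and sulfur nucleophiles on 2,3-epoxycyclohexanones. One further dehydrogenation under the conditions of step 14 takes F3 to 23, where the route is rejoined.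

Step 14 (aromatisation). The catalytic dehydrogenation may stall at the enone stage, or the palladium may be deactivated by the electron-rich ring D. The fallback replaces the catalytic aerobic process by two stoichiometric, enol-silane-directed Saegusa–Ito oxidations. It sets out from 22: LiN(SiMe3)2 and Me3SiCl at −78 °C give the trimethylsilyl enol ether F4 on the CH2 side, and Pd(OAc)2 in MeCN gives the macrocyclic 6-aryloxycyclohex-2-enone F5. Me3SiOSO2CF3/Et3N then give the silyl dienol ether F6, and a second Pd(OAc)2 oxidation gives the dienone, which tautomerises to 23, where the route is rejoined. The regiochemistry of the first enolisation is not critical, since either enone leads to the same phenol.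

Step 12 (alpha-bromination). Electrophilic bromine may attack the free C–H of the tetraoxygenated ring D or the silylated ring A, or a second bromine may enter. The fallback installs an oxygen leaving group instead of a halogen. It sets out from 18 through 19: PhI(OH)OTs in CH2Cl2 at 0 °C, then mild acidic work-up, should give the alpha-tosyloxy ketone F7. Cyclisation of F7 under the conditions of step 13, with tosylate as the leaving group, comes back to the route at 22.

**Further compounds**

F1 | step 13 | 4-[2-(3-{3,6-bis(benzyloxy)-2-[2-(4-hydroxyphenyl)ethyl]-4-methoxyphenoxy}phenyl)ethyl]cyclohex-2-en-1-one, racemic | COc1cc(OCc2ccccc2)c(Oc2cccc(CCC3CCC(=O)C=C3)c2)c(CCc2ccc(O)cc2)c1OCc1ccccc1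
F2 | step 13 | 2,3-epoxide of F1 (2,3-epoxy-4-substituted cyclohexanone), racemic diastereomer mixture | COc1cc(OCc2ccccc2)c(Oc2cccc(CCC3CCC(=O)C4OC34)c2)c(CCc2ccc(O)cc2)c1OCc1ccccc1
F3 | step 13 | macrocyclic 2-aryloxycyclohex-2-en-1-one (22 with a C2=C3 double bond in ring C), racemic | COc1cc(OCc5ccccc5)c2Oc3cccc(c3)CCC3CCC(=O)C(=C3)Oc3ccc(cc3)CCc2c1OCc1ccccc1
F4 | step 14 | trimethylsilyl enol ether of 22 on the CH2 side (C1=C6), racemic diastereomer mixture | COc1cc(OCc5ccccc5)c2Oc3cccc(c3)CCC3CC=C(O[Si](C)(C)C)C(C3)Oc3ccc(cc3)CCc2c1OCc1ccccc1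
F5 | step 14 | macrocyclic 6-aryloxy-4-substituted cyclohex-2-en-1-one, racemic diastereomer mixture | COc1cc(OCc5ccccc5)c2Oc3cccc(c3)CCC3C=CC(=O)C(C3)Oc3ccc(cc3)CCc2c1OCc1ccccc1
F6 | step 14 | trimethylsilyl dienol ether of F5, racemic | COc1cc(OCc5ccccc5)c2Oc3cccc(c3)CCC3C=CC(O[Si](C)(C)C)=C(C3)Oc3ccc(cc3)CCc2c1OCc1ccccc1
F7 | step 12 | 2-(tosyloxy) analogue of 21 (alpha-tosyloxy ketone phenol), racemic diastereomer mixture | COc1cc(OCc2ccccc2)c(Oc2cccc(CCC3CCC(=O)C(OS(=O)(=O)c4ccc(C)cc4)C3)c2)c(CCc2ccc(O)cc2)c1OCc1ccccc1
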